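**Retrosynthetic overview**
- The target comes from global hydrogenolysis of a protected trimer in which an o-xylylene strap joins O5 of the top unit to O5 of the middle unit.
- Both interflavan bonds come from one Lewis-acid operation on a C2-symmetric, strapped bis(4-alkoxy-epicatechin gallate) plus tetra-O-benzylcatechin. The strap delivers C6 of one half to C4 of the other (4β→6), and the remaining C4 cation takes catechin C8 (4β→8).
- The strapped bis-electrophile comes from double C4–H oxidation of a strapped bis(epicatechin gallate).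
- Key step: ring C of the top unit and ring C of the middle unit are formed together by a double enantioselective hetero-Diels–Alder reaction of a strapped bis(o-quinone methide) with a (Z)-styryl gallate. This sets 2,3-cis and brings in both galloyl esters.
- Ring order: rings A and B are bought as arenes; the two rings C of the gallate units are formed at once; ring C of the bottom unit comes with (+)-catechin.

The chiral acid in step 6 is defined as the antipode that gives the (2R,3R) sense in a screen.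

**Step 1**
Reactants: 1 2,4,6-trihydroxybenzaldehyde; 2 benzyl bromide
Product: 3 4-(benzyloxy)-2,6-dihydroxybenzaldehyde
Conditions: BnBr (1.0 equiv), CsHCO3 (1.2 equiv), MeCN, 60 °C
Reagents that add atoms: benzyl bromide, BrCc1ccccc1
Why: Williamson etherification in which the para hydroxyl, the most acidic one and the only one not hydrogen-bonded to the formyl group, is alkylated selectively by one equivalent of halide; no stereocentre is formed.

**Step 2**
Reactants: 3 4-(benzyloxy)-2,6-dihydroxybenzaldehyde (two molecules per molecule of 4); 4 1,2-bis(bromomethyl)benzene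
Product: 5 strapped bis-aldehyde 1,2-bis{[5-(benzyloxy)-2-formyl-3-hydroxyphenoxy]methyl}benzene
Conditions: 3 (2.1 equiv), 4 (1.0 equiv, added slowly), K2CO3 (2.5 equiv), DMF, rt; excess 3 recovered
Reagents that add atoms: 4-(benzyloxy)-2,6-dihydroxybenzaldehyde (the second molecule of 3), O=Cc1c(O)cc(OCc2ccccc2)cc1O; 1,2-bis(bromomethyl)benzene, BrCc1ccccc1CBr
Why: Double Williamson etherification in which each of the two benzylic bromides of one molecule of 4 alkylates one ortho hydroxyl of a separate molecule of 3 (2 × 3 + 4 → 5 + 2 HBr); the remaining ortho hydroxyl of each aldehyde stays locked in its hydrogen bond to the formyl oxygen, so the strap sits on the oxygen that becomes O5 and the future O1 stays free.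

**Step 3**
Reactants: 5 strapped bis-aldehyde
Product: 6 strapped bis(salicyl alcohol) 1,2-bis{[5-(benzyloxy)-3-hydroxy-2-(hydroxymethyl)phenoxy]methyl}benzene
Conditions: NaBH4, THF/MeOH, 0 °C; pH 7 buffer
Reagents that add atoms: none
Why: Borohydride reduction of both aryl aldehydes gives the o-hydroxybenzyl alcohols that serve as o-quinone methide precursors, and the cold neutral work-up avoids premature ionisation.

**Step 4**
Reactants: 7 3,4-bis(benzyloxy)benzaldehyde; 8 dimethyl (1-diazo-2-oxopropyl)phosphonate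
Product: 9 1,2-bis(benzyloxy)-4-ethynylbenzene
Conditions: 8 (1.2 equiv), K2CO3, MeOH/THF, rt
Reagents that add atoms: dimethyl (1-diazo-2-oxopropyl)phosphonate, CC(=O)C(=[N+]=[N-])P(=O)(OC)OC
Why: Ohira–Bestmann variant of the Seyferth–Gilbert homologation, in which methoxide deacylates 8 to the diazomethylphosphonate anion that olefinates the aldehyde and then loses N2 with a 1,2-hydride shift to give the terminal alkyne.

**Step 5**
Reactants: 9 1,2-bis(benzyloxy)-4-ethynylbenzene; 10 3,4,5-tris(benzyloxy)benzoic acid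
Product: 11 (Z)-2-[3,4-bis(benzyloxy)phenyl]ethenyl 3,4,5-tris(benzyloxy)benzoate
Conditions: [RuCl2(p-cymene)]2 (1 mol %), P(4-ClC6H4)3 (3 mol %), DMAP (4 mol %), toluene, 60 °C
Reagents that add atoms: 3,4,5-tris(benzyloxy)benzoic acid, OC(=O)c1cc(OCc2ccccc2)c(OCc2ccccc2)c(OCc2ccccc2)c1
Why: Anti-Markovnikov hydro-acyloxylation of a terminal alkyne catalysed by [RuCl2(p-cymene)]2, in which the carboxylate adds to the alpha carbon of a metal vinylidene and protonolysis gives the (Z)-enol ester whose geometry later becomes the 2,3-cis relationship.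

**Step 6**
Reactants: 6 strapped bis(salicyl alcohol); 11 (Z)-enol gallate (two molecules add)
Product: 13 strapped bis(epicatechin gallate) dodecabenzyl ether, via strapped bis(o-quinone methide) 12 (not isolated)
Conditions: 11 (6 equiv, excess recovered), 3,3'-bis(2,4,6-triisopropylphenyl)-1,1'-binaphthyl-2,2'-diyl N-triflylphosphoramide (10 mol %, antipode that gives 2R,3R), 5 Å MS, PhCF3, –20 °C, slow addition of 6; meso isomer removed on silica
Reagents that add atoms: (Z)-2-[3,4-bis(benzyloxy)phenyl]ethenyl 3,4,5-tris(benzyloxy)benzoate, O=C(O/C=C\c1ccc(OCc2ccccc2)c(OCc2ccccc2)c1)c1cc(OCc2ccccc2)c(OCc2ccccc2)c(OCc2ccccc2)c1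
Why: Proposed new method: acid-promoted loss of water from each o-hydroxybenzyl alcohol gives an o-quinone methide, held as a contact ion pair by the chiral phosphoramide, which undergoes an inverse-electron-demand hetero-Diels–Alder reaction with the electron-rich (Z)-enol ester (closest known reaction type: chiral Brønsted acid catalysed [4+2] cycloaddition of in situ o-quinone methides with styrenes and enol ethers), the quinone methide oxygen bonding to the benzylic carbon that carries the dialkoxyphenyl group so that O1–C2 and C3–C4 form and both rings C close in one operation, the suprafacial addition turning the Z geometry into 2,3-cis, the catalyst-controlled face selection setting (2R,3R) in both halves, and the two-directional run diverting most of the minor sense into a separable meso isomer.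

**Step 7**
Reactants: 13 strapped bis(epicatechin gallate) dodecabenzyl ether; 14 2-ethoxyethanol
Product: 15 strapped bis[4β-(2-ethoxyethoxy)epicatechin gallate] dodecabenzyl ether
Conditions: DDQ (2.4 equiv), 14 (20 equiv), CH2Cl2, rt
Reagents that add atoms: 2-ethoxyethanol, CCOCCO
Why: DDQ hydride abstraction at the electron-rich benzylic C4 of each ring C (the known C4 oxidation of benzylated flavan-3-ols) is followed by capture of the cation by the alcohol anti to the participating 3-O-galloyl group, giving the 3,4-trans (4β, 4S) ethers, while the large excess of alcohol outruns the strapped arene.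

**Step 8**
Reactants: 16 (+)-catechin; 2 benzyl bromide
Product: 17 5,7,3',4'-tetra-O-benzyl-(+)-catechin
Conditions: BnBr (4.4 equiv), K2CO3, DMF, 0 °C to rt
Reagents that add atoms: benzyl bromide, BrCc1ccccc1
Why: Fourfold Williamson etherification of the phenols of the chiral-pool flavan-3-ol, in which carbonate base does not alkylate the secondary 3-OH and the (2R,3S) centres are untouched.

**Step 9**
Reactants: 15 strapped bis[4β-(2-ethoxyethoxy)epicatechin gallate] dodecabenzyl ether; 17 5,7,3',4'-tetra-O-benzyl-(+)-catechin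
Product: 19 strapped hexadecabenzyl trimer, via macrocyclic mono-ether 18 (not isolated)
Conditions: 17 (1.5 equiv), Me3SiOSO2CF3 (TMSOTf, 0.5 equiv), CH2Cl2 (1 mM), 4 Å MS, –40 to –20 °C; Et3N
Reagents that add atoms: 5,7,3',4'-tetra-O-benzyl-(+)-catechin, C(c1ccccc1)Oc1cc(OCc3ccccc3)c2c(c1)O[C@H](c1ccc(OCc3ccccc3)c(OCc3ccccc3)c1)[C@@H](O)C2
Why: Proposed new method: Lewis-acid ionisation of a C4 ether gives a benzylic cation bridged by the neighbouring galloyl carbonyl (closest known reaction type: TMSOTf-mediated Friedel–Crafts coupling of 4-alkoxyflavan-3-yl esters with benzylated flavan-3-ols), and at high dilution the strap delivers C6 of the other half to the face anti to the ester (4β→6, ring of eleven atoms), after which the second cation, which cannot reach an arene of its own molecule, is taken by C8 of 17 again anti to its ester (4β→8), the C2 symmetry of 15 making either order of the two events give the same connectivity.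

**Step 10**
Reactants: 19 strapped hexadecabenzyl trimer
Product: 20 CNP0112921.1
Conditions: H2 (1 atm), Pd(OH)2/C, THF/MeOH/H2O, rt
Reagents that add atoms: none
Why: Global hydrogenolysis over Pd(OH)2/C cleaves the sixteen benzyl ethers and both benzylic C–O bonds of the o-xylylene strap while the galloyl esters, the interflavan bonds and all eight stereocentres are untouched.

**Compound list**

1 | 2,4,6-trihydroxybenzaldehyde | O=Cc1c(O)cc(O)cc1O | starting material
2 | benzyl bromide | BrCc1ccccc1 | starting material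
3 | 4-(benzyloxy)-2,6-dihydroxybenzaldehyde | O=Cc1c(O)cc(OCc2ccccc2)cc1O | intermediate
4 | 1,2-bis(bromomethyl)benzene | BrCc1ccccc1CBr | starting material
5 | 1,2-bis{[5-(benzyloxy)-2-formyl-3-hydroxyphenoxy]methyl}benzene | O=Cc1c(O)cc(OCc2ccccc2)cc1OCc1ccccc1COc1cc(OCc2ccccc2)cc(O)c1C=O | intermediate
6 | 1,2-bis{[5-(benzyloxy)-3-hydroxy-2-(hydroxymethyl)phenoxy]methyl}benzene | OCc1c(O)cc(OCc2ccccc2)cc1OCc1ccccc1COc1cc(OCc2ccccc2)cc(O)c1CO | intermediate
7 | 3,4-bis(benzyloxy)benzaldehyde | O=Cc1ccc(OCc2ccccc2)c(OCc2ccccc2)c1 | starting material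
8 | dimethyl (1-diazo-2-oxopropyl)phosphonate | CC(=O)C(=[N+]=[N-])P(=O)(OC)OC | starting material
9 | 1,2-bis(benzyloxy)-4-ethynylbenzene | C#Cc1ccc(OCc2ccccc2)c(OCc2ccccc2)c1 | intermediate
10 | 3,4,5-tris(benzyloxy)benzoic acid | OC(=O)c1cc(OCc2ccccc2)c(OCc2ccccc2)c(OCc2ccccc2)c1 | starting material
11 | (Z)-2-[3,4-bis(benzyloxy)phenyl]ethenyl 3,4,5-tris(benzyloxy)benzoate | O=C(O/C=C\c1ccc(OCc2ccccc2)c(OCc2ccccc2)c1)c1cc(OCc2ccccc2)c(OCc2ccccc2)c(OCc2ccccc2)c1 | intermediate
12 | strapped bis(o-quinone methide): 1,2-bis{[3-(benzyloxy)-6-methylidene-5-oxocyclohexa-1,3-dien-1-yloxy]methyl}benzene | C=C1C(=O)C=C(OCc2ccccc2)C=C1OCc1ccccc1COC1=CC(OCc2ccccc2)=CC(=O)C1=C | intermediate (not isolated)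
13 | 1,2-bis{[(2R,3R)-7-(benzyloxy)-2-[3,4-bis(benzyloxy)phenyl]-3-[3,4,5-tris(benzyloxy)benzoyloxy]chroman-5-yloxy]methyl}benzene (2,3-cis in both halves) | c1ccc(COc2cc(OCc4ccccc4)cc3c2C[C@@H](OC(=O)c4cc(OCc5ccccc5)c(OCc5ccccc5)c(OCc5ccccc5)c4)[C@@H](c4ccc(OCc5ccccc5)c(OCc5ccccc5)c4)O3)c(COc2cc(OCc4ccccc4)cc3c2C[C@@H](OC(=O)c4cc(OCc5ccccc5)c(OCc5ccccc5)c(OCc5ccccc5)c4)[C@@H](c4ccc(OCc5ccccc5)c(OCc5ccccc5)c4)O3)c1 | intermediate
14 | 2-ethoxyethanol | CCOCCO | starting material
15 | (2R,3R,4S)-4-(2-ethoxyethoxy) derivative of 13 in both halves (2,3-cis, 3,4-trans) | c1ccc(COc2cc(OCc4ccccc4)cc3c2[C@H](OCCOCC)[C@@H](OC(=O)c4cc(OCc5ccccc5)c(OCc5ccccc5)c(OCc5ccccc5)c4)[C@@H](c4ccc(OCc5ccccc5)c(OCc5ccccc5)c4)O3)c(COc2cc(OCc4ccccc4)cc3c2[C@H](OCCOCC)[C@@H](OC(=O)c4cc(OCc5ccccc5)c(OCc5ccccc5)c(OCc5ccccc5)c4)[C@@H](c4ccc(OCc5ccccc5)c(OCc5ccccc5)c4)O3)c1 | intermediate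
16 | (+)-catechin, (2R,3S) | Oc1cc(O)c2c(c1)O[C@H](c1ccc(O)c(O)c1)[C@@H](O)C2 | starting material
17 | 5,7,3',4'-tetra-O-benzyl-(+)-catechin, (2R,3S), free 3-OH | C(c1ccccc1)Oc1cc(OCc3ccccc3)c2c(c1)O[C@H](c1ccc(OCc3ccccc3)c(OCc3ccccc3)c1)[C@@H](O)C2 | intermediate
18 | macrocyclic dimer: the two (2R,3R) gallate halves joined C4(β)→C6 (3,4-trans in the upper half) and O5–CH2C6H4CH2–O5; the lower half keeps its 4β-(2-ethoxyethoxy) group; all other phenols benzylated | O=C(O[C@@H]1[C@@H](c2c(OCc5ccccc5)cc3c(c2OCc6ccccc6C9)[C@H](OCCOCC)[C@@H](OC(=O)c2cc(OCc5ccccc5)c(OCc5ccccc5)c(OCc5ccccc5)c2)[C@@H](c2ccc(OCc5ccccc5)c(OCc5ccccc5)c2)O3)c2c(O9)cc(OCc5ccccc5)cc2O[C@@H]1c1ccc(OCc5ccccc5)c(OCc5ccccc5)c1)c1cc(OCc5ccccc5)c(OCc5ccccc5)c(OCc5ccccc5)c1 | intermediate (not isolated)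
19 | strapped hexadecabenzyl trimer: 18 with C8 of tetra-O-benzylcatechin on C4(β) of the lower gallate half in place of the ether (3,4-trans); bottom 3-OH free | O=C(O[C@@H]1[C@@H](c2c(OCc5ccccc5)cc3c(c2OCc6ccccc6C9)[C@H](c2c(OCc5ccccc5)cc(OCc5ccccc5)c4c2O[C@H](c2ccc(OCc5ccccc5)c(OCc5ccccc5)c2)[C@@H](O)C4)[C@@H](OC(=O)c2cc(OCc5ccccc5)c(OCc5ccccc5)c(OCc5ccccc5)c2)[C@@H](c2ccc(OCc5ccccc5)c(OCc5ccccc5)c2)O3)c2c(O9)cc(OCc5ccccc5)cc2O[C@@H]1c1ccc(OCc5ccccc5)c(OCc5ccccc5)c1)c1cc(OCc5ccccc5)c(OCc5ccccc5)c(OCc5ccccc5)c1 | intermediate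
20 | target; top (2R,3R,4S), middle (2R,3R,4R), bottom (2R,3S) | O=C(O[C@@H]1[C@@H](c2c(O)cc3c(c2O)[C@H](c2c(O)cc(O)c4c2O[C@H](c2ccc(O)c(O)c2)[C@@H](O)C4)[C@@H](OC(=O)c2cc(O)c(O)c(O)c2)[C@@H](c2ccc(O)c(O)c2)O3)c2c(O)cc(O)cc2O[C@@H]1c1ccc(O)c(O)c1)c1cc(O)c(O)c(O)c1 | target

**Totals**
Total step count: 10. Longest linear sequence: 7 steps (1, 2, 3, 6, 7, 9, 10).

**Three steps most likely to fail**

Step 6. The risks are low enantioselectivity with a quinone methide that has no substituent on the methide carbon, partial loss of the Z geometry through a stepwise path, and Friedel–Crafts capture of a quinone methide by the strapped arene. The fallback sets out from alkyne 9 (with 6) and returns at 13. It replaces catalyst control by a removable chiral ester. The [RuCl2(p-cymene)]2-catalysed addition of step 5 is run with N-Boc-L-proline to give (Z)-2-[3,4-bis(benzyloxy)phenyl]ethenyl N-Boc-L-prolinate F1. Its double cycloaddition with 6 under an achiral acid (diphenyl phosphate) gives three diastereomeric bis-esters, separable on silica because each carries two L-proline units; the all-(2R,3R) isomer is strapped bis(flavan-3-yl N-Boc-L-prolinate) F2. K2CO3/MeOH removes both prolinates to give strapped bis(flavan-3-ol) F3, whose configuration is checked by hydrogenolysis of a sample to (–)-epicatechin. Double esterification with acid 10 (EDC·HCl, DMAP) then gives 13.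

Step 9. The risks are capture of both cations by 17 and oligomerisation of the second cation before 17 arrives. The fallback sets out from 13 and returns at 19, making the two interflavan bonds in separate operations. DDQ (1.0 equiv) without alcohol at 1 mM gives a cross-dehydrogenative Friedel–Crafts macrocyclisation to macrocyclic 4β→6 dimer F4, whose lower half still has CH2 at C4. A second DDQ oxidation in the presence of 14 gives 18, now isolated. It has a single electrophilic site and is coupled with excess 17 under TMSOTf to give 19.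

Step 7. The risks are that hydride abstraction next to a 3-O-acyl group is slower than with a free 3-OH, and that the strapped arene may take the cation before the alcohol does. The fallback sets out from 5 and returns at 15, carrying the C4 oxygen in from the aldehyde oxidation level. Compound 5 is converted with 14 and a trace of acid into strapped bis[bis(2-ethoxyethyl) acetal] F5. Ionisation of each acetal by the chiral acid of step 6 (as the enantiomer that delivers 15) gives a 4-alkoxy o-quinone methide (an oxocarbenium ion) that undergoes the same [4+2] cycloaddition with 11. Acid equilibration of C4 in the presence of the released alcohol gives the 3,4-trans ethers 15 directly, with no C–H oxidation.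

**Further compounds**

F1 | step 6 | (Z)-2-[3,4-bis(benzyloxy)phenyl]ethenyl (2S)-1-(tert-butoxycarbonyl)pyrrolidine-2-carboxylate | CC(C)(C)OC(=O)N1CCC[C@H]1C(=O)O/C=C\c1ccc(OCc2ccccc2)c(OCc2ccccc2)c1
F2 | step 6 | strapped bis(flavan-3-yl N-Boc-L-prolinate): 13 with an (S)-N-Boc-prolyl ester in place of each galloyl ester, (2R,3R) in both halves | c1ccc(COc2cc(OCc4ccccc4)cc3c2C[C@@H](OC(=O)[C@@H]4CCCN4C(=O)OC(C)(C)C)[C@@H](c4ccc(OCc5ccccc5)c(OCc5ccccc5)c4)O3)c(COc2cc(OCc4ccccc4)cc3c2C[C@@H](OC(=O)[C@@H]4CCCN4C(=O)OC(C)(C)C)[C@@H](c4ccc(OCc5ccccc5)c(OCc5ccccc5)c4)O3)c1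
F3 | step 6 | strapped bis(flavan-3-ol): 1,2-bis{[(2R,3R)-7-(benzyloxy)-2-[3,4-bis(benzyloxy)phenyl]-3-hydroxychroman-5-yloxy]methyl}benzene | c1ccc(COc2cc(OCc4ccccc4)cc3c2C[C@@H](O)[C@@H](c4ccc(OCc5ccccc5)c(OCc5ccccc5)c4)O3)c(COc2cc(OCc4ccccc4)cc3c2C[C@@H](O)[C@@H](c4ccc(OCc5ccccc5)c(OCc5ccccc5)c4)O3)c1
F4 | step 9 | macrocyclic 4β→6 dimer: 18 with CH2 at C4 of the lower half in place of the 2-ethoxyethoxy group | O=C(O[C@@H]1[C@@H](c2c(OCc5ccccc5)cc3c(c2OCc6ccccc6C9)C[C@@H](OC(=O)c2cc(OCc5ccccc5)c(OCc5ccccc5)c(OCc5ccccc5)c2)[C@@H](c2ccc(OCc5ccccc5)c(OCc5ccccc5)c2)O3)c2c(O9)cc(OCc5ccccc5)cc2O[C@@H]1c1ccc(OCc5ccccc5)c(OCc5ccccc5)c1)c1cc(OCc5ccccc5)c(OCc5ccccc5)c(OCc5ccccc5)c1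
F5 | step 7 | strapped bis[bis(2-ethoxyethyl) acetal] of 5 | CCOCCOC(OCCOCC)c1c(O)cc(OCc2ccccc2)cc1OCc1ccccc1COc1cc(OCc2ccccc2)cc(O)c1C(OCCOCC)OCCOCC
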